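The route rests on disconnecting the C2–C3 bond of the flavan pyran ring. Its O1–C2(aryl)/C3–OH trans array is the syn-hydroboration signature of a C2=C3 enol ether, so the precursor is an aryl 4-(benzyloxy)benzoate bearing an ortho-allyl group: the ester carbon is C2, the internal allyl carbon C3. A Tebbe-mediated olefinic-ester cyclization (methylenation, then ring-closing metathesis) joins them in one operation to a 2-aryl-4H-chromene; asymmetric hydroboration then sets C2 and C3. The spiro-benzofuranone/dihydrofuran unit is added afterwards at C8/O7 by a diastereoselective Rh-carbene C–H insertion into the 7-O-(4-benzyloxybenzyl) ether and a brominative O-spirocyclization.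

Key step: step 5

Assumption: the sense of induction of IpcBH2 (step 6) and of Rh2(S-PTTL)4 (step 12) is assigned by analogy with 1-arylcycloalkenes and with 2-(benzyloxy)aryl diazoacetates respectively; if either proves opposite, the antipodal reagent is used.

Step 1
Reactants: 1 phloroglucinol; 2 4-(benzyloxy)benzyl chloride
Product: 3 3,5-bis{[4-(benzyloxy)benzyl]oxy}phenol
Conditions: 2 (2.0 equiv), K2CO3, DMF, 0 °C to rt; chromatography
Reagents that add atoms: none
Why: Williamson O-alkylation of phloroglucinol, in which the bis-ether should be the main component of the statistical mixture at two equivalents and is separated from mono- and tris-ethers; one of the two identical ethers later serves as the C–H insertion site at O7 and the other as the O5 protecting group.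

Step 2
Reactants: 3 3,5-bis{[4-(benzyloxy)benzyl]oxy}phenol; 4 allyl bromide
Product: 5 1-(allyloxy)-3,5-bis{[4-(benzyloxy)benzyl]oxy}benzene
Conditions: K2CO3, acetone, reflux
Reagents that add atoms: none
Why: Williamson O-allylation of the remaining phenol, with a weak base in a polar aprotic solvent favouring O- over C-alkylation.

Step 3
Reactants: 5 1-(allyloxy)-3,5-bis{[4-(benzyloxy)benzyl]oxy}benzene
Product: 6 2-allyl-3,5-bis{[4-(benzyloxy)benzyl]oxy}phenol
Conditions: N,N-diethylaniline, 190 °C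
Reagents that add atoms: none
Why: Aromatic Claisen rearrangement ([3,3]-sigmatropic shift, then tautomerization) delivers the allyl group to one of the two equivalent ortho positions, placing the future C4/C3 next to the phenol oxygen (future O1), while the basic solvent protects the benzylic ethers.

Step 4
Reactants: 6 2-allyl-3,5-bis{[4-(benzyloxy)benzyl]oxy}phenol; 7 4-(benzyloxy)benzoyl chloride
Product: 8 2-allyl-3,5-bis{[4-(benzyloxy)benzyl]oxy}phenyl 4-(benzyloxy)benzoate
Conditions: Et3N, DMAP (cat.), CH2Cl2, 0 °C to rt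
Reagents that add atoms: none
Why: DMAP-catalysed O-acylation of the phenol with the aroyl chloride installs the future C2, already carrying its aryl group, on O1.

Step 5
Reactants: 8 2-allyl-3,5-bis{[4-(benzyloxy)benzyl]oxy}phenyl 4-(benzyloxy)benzoate
Product: 10 5,7-bis{[4-(benzyloxy)benzyl]oxy}-2-[4-(benzyloxy)phenyl]-4H-chromene, via aryl vinyl ether 9 (not isolated)
Conditions: Tebbe reagent (4 equiv), pyridine (cat.), THF, 25 °C then 65 °C; basic work-up, Et3N-deactivated silica
Reagents that add atoms: none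
Why: Titanocene methylidene first methylenates the aryl ester carbonyl through an oxatitanacyclobutane to give the 1-aryloxy-1-arylethene 9; on heating, the same Ti=CH2 engages the terminal allyl alkene and the resulting alkylidene closes onto the 1,1-disubstituted enol ether through titanacyclobutanes, expelling ethylene and forging C2=C3. The closest known reaction types are the Tebbe-mediated tandem ester methylenation/ring-closing olefin metathesis of olefinic esters to cyclic enol ethers and the Tebbe methylenation of aryl benzoates to 1-aryloxystyrenes. The pyran ring closes by ring-closing metathesis (six-membered, both new sp2 carbons endocyclic), favoured by the ortho relationship of the allyl and aryloxy groups. No stereocentre is formed; the step deliberately delivers the prochiral C2=C3 enol ether whose syn-hydroboration in step 6 sets C2 and C3 trans. The selectivity needed is carbonyl methylenation before alkene consumption, and cyclization over oligomerization and over allyl-to-propenyl isomerization (which would contract the ring to a 2-arylbenzofuran); the ester is the only carbonyl in 8, the enol ether cannot homodimerize, and base-buffered, acid-free conditions preserve the acid-labile 4H-chromene.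

Step 6
Reactants: 10 5,7-bis{[4-(benzyloxy)benzyl]oxy}-2-[4-(benzyloxy)phenyl]-4H-chromene
Product: 12 (2R,3S)-5,7-bis{[4-(benzyloxy)benzyl]oxy}-2-[4-(benzyloxy)phenyl]chroman-3-ol, via organoborane 11 (not isolated)
Conditions: IpcBH2 [from (+)-α-pinene] (1.2 equiv), Et2O/THF, −25 to 0 °C; then NaOH, H2O2, 0 °C to rt; recrystallization
Reagents that add atoms: hydrogen peroxide, OO
Why: Asymmetric hydroboration–oxidation places boron on C3 (β to the ring oxygen, away from the aryl-bearing carbon) and hydrogen on C2 from the same face, so 2-aryl and 3-OH are trans; the isopinocampheyl group selects the alkene face as it does for 1-arylcycloalkenes to set (2R,3S), and oxidation proceeds with retention.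

Step 7
Reactants: 12 (2R,3S)-5,7-bis{[4-(benzyloxy)benzyl]oxy}-2-[4-(benzyloxy)phenyl]chroman-3-ol
Product: 13 (2R,3S)-3-(benzyloxy)-5,7-bis{[4-(benzyloxy)benzyl]oxy}-2-[4-(benzyloxy)phenyl]chromane
Conditions: NaH, BnBr, Bu4NI (cat.), DMF, 0 °C to rt
Reagents that add atoms: benzyl bromide, BrCc1ccccc1
Why: Williamson O-benzylation of the secondary alkoxide masks the 3-OH against the base, carbenoid and enolate chemistry that follows, without touching a stereocentre.

Step 8
Reactants: 13 (2R,3S)-3-(benzyloxy)-5,7-bis{[4-(benzyloxy)benzyl]oxy}-2-[4-(benzyloxy)phenyl]chromane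
Product: 14 (2R,3S)-3-(benzyloxy)-8-bromo-5,7-bis{[4-(benzyloxy)benzyl]oxy}-2-[4-(benzyloxy)phenyl]chromane
Conditions: NBS (1.0 equiv), CH2Cl2, −78 to 0 °C
Reagents that add atoms: N-bromosuccinimide, O=C1CCC(=O)N1Br
Why: Electrophilic aromatic bromination, which in 5,7-di-O-benzylated flavan-3-ol ethers is expected at C8 (between O7 and the ring oxygen) in preference to C6, the para-blocked anisole-type rings being far less activated.

Step 9
Reactants: 15 2',4',6'-trihydroxyacetophenone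
Product: 16 1-[2,4,6-tris(triisopropylsilyloxy)phenyl]ethan-1-one
Conditions: TIPSOTf (3.6 equiv), 2,6-lutidine, CH2Cl2, 0 to 40 °C
Reagents that add atoms: triisopropylsilyl triflate, CC(C)[Si](OS(=O)(=O)C(F)(F)F)(C(C)C)C(C)C
Why: Silylation of the three phenols with the reactive silyl triflate; bulky silyl ethers are chosen because they survive the basic steps, are poor partners for oxonium-ylide formation with the later carbenoid, and are all released by fluoride in step 13.

Step 10
Reactants: 14 (2R,3S)-3-(benzyloxy)-8-bromo-5,7-bis{[4-(benzyloxy)benzyl]oxy}-2-[4-(benzyloxy)phenyl]chromane; 16 1-[2,4,6-tris(triisopropylsilyloxy)phenyl]ethan-1-one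
Product: 17 2-{(2R,3S)-3-(benzyloxy)-5,7-bis{[4-(benzyloxy)benzyl]oxy}-2-[4-(benzyloxy)phenyl]chroman-8-yl}-1-[2,4,6-tris(triisopropylsilyloxy)phenyl]ethan-1-one
Conditions: Pd2(dba)3 (2.5 mol %), XPhos (6 mol %), K3PO4, toluene, 100 °C
Reagents that add atoms: none
Why: Palladium-catalysed ketone α-arylation (Buchwald–Hartwig type) of the methyl-ketone enolate with the hindered, electron-rich aryl bromide, using a bulky biarylphosphine and the mild base K3PO4 that tolerates aryl silyl ethers; crowding should stop the reaction after monoarylation.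

Step 11
Reactants: 17 2-{(2R,3S)-3-(benzyloxy)-5,7-bis{[4-(benzyloxy)benzyl]oxy}-2-[4-(benzyloxy)phenyl]chroman-8-yl}-1-[2,4,6-tris(triisopropylsilyloxy)phenyl]ethan-1-one
Product: 18 2-{(2R,3S)-3-(benzyloxy)-5,7-bis{[4-(benzyloxy)benzyl]oxy}-2-[4-(benzyloxy)phenyl]chroman-8-yl}-2-diazo-1-[2,4,6-tris(triisopropylsilyloxy)phenyl]ethan-1-one
Conditions: p-ABSA (1.5 equiv), DBU, MeCN, 0 °C to rt
Reagents that add atoms: 4-acetamidobenzenesulfonyl azide, CC(=O)Nc1ccc(cc1)S(=O)(=O)N=[N+]=[N-]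
Why: Regitz diazo transfer to the doubly activated (aryl, aroyl) methylene gives the aryl aroyl diazomethane, a donor/acceptor carbene precursor.

Step 12
Reactants: 18 2-{(2R,3S)-3-(benzyloxy)-5,7-bis{[4-(benzyloxy)benzyl]oxy}-2-[4-(benzyloxy)phenyl]chroman-8-yl}-2-diazo-1-[2,4,6-tris(triisopropylsilyloxy)phenyl]ethan-1-one
Product: 19 {(2R,3S,8R,9S)-3-(benzyloxy)-5-{[4-(benzyloxy)benzyl]oxy}-2,8-bis[4-(benzyloxy)phenyl]-3,4,8,9-tetrahydro-2H-furo[2,3-h]chromen-9-yl}[2,4,6-tris(triisopropylsilyloxy)phenyl]methanone (8-aryl and 9-aroyl cis)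
Conditions: Rh2(S-PTTL)4 (2 mol %), toluene, −60 to −20 °C, slow addition of 18
Reagents that add atoms: none
Why: Rh(II)-carbenoid intramolecular 1,5-C–H insertion into the doubly activated benzylic C–H of the 7-O-(4-benzyloxybenzyl) ether closes the dihydrofuran, the N-phthaloyl-tert-leucinate ligands discriminating the diastereotopic benzylic hydrogens to set the aryl-bearing carbon (the cis-9-aroyl isomer is expected, and C9 is enolized in step 13 so its configuration is inconsequential); the bulky silyl ethers disfavour oxonium-ylide formation, the 5-O ether is out of reach and the flavan C2–H points away from C8.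

Step 13
Reactants: 19 {(2R,3S,8R,9S)-3-(benzyloxy)-5-{[4-(benzyloxy)benzyl]oxy}-2,8-bis[4-(benzyloxy)phenyl]-3,4,8,9-tetrahydro-2H-furo[2,3-h]chromen-9-yl}[2,4,6-tris(triisopropylsilyloxy)phenyl]methanone
Product: 21 (2S,2'R,3'S,8'S)-3'-(benzyloxy)-5'-{[4-(benzyloxy)benzyl]oxy}-2',8'-bis[4-(benzyloxy)phenyl]-4,6-dihydroxy-3',4'-dihydro-2'H,3H,8'H-spiro[1-benzofuran-2,9'-furo[2,3-h]chromen]-3-one, via bromoketone 20 (not isolated)
Conditions: KHMDS, THF, −78 °C; NBS, −78 °C; then TBAF (3.5 equiv), −78 to 0 °C; aq NH4Cl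
Reagents that add atoms: none
Why: α-Bromination of the ketone at C9 followed by fluoride-triggered 5-exo-tet displacement by the liberated ortho-phenoxide (the classical closure of 2,2-disubstituted benzofuran-3(2H)-ones): bromine enters anti to the adjacent 8-aryl group and the phenoxide displaces it with inversion, placing the ring oxygen cis to that aryl group and setting the spiro centre (S) relative to the fixed CH (an SN1-like closure should converge on the same less congested isomer), while β-elimination of the ring phenoxide from the enolate is stereoelectronically disfavoured.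

Step 14
Reactants: 21 (2S,2'R,3'S,8'S)-3'-(benzyloxy)-5'-{[4-(benzyloxy)benzyl]oxy}-2',8'-bis[4-(benzyloxy)phenyl]-4,6-dihydroxy-3',4'-dihydro-2'H,3H,8'H-spiro[1-benzofuran-2,9'-furo[2,3-h]chromen]-3-one
Product: 22 CNP0228515.1, (2S,2'R,3'S,8'S)-3',4,5',6-tetrahydroxy-2',8'-bis(4-hydroxyphenyl)-3',4'-dihydro-2'H,3H,8'H-spiro[1-benzofuran-2,9'-furo[2,3-h]chromen]-3-one
Conditions: H2 (1 atm), Pd(OH)2/C, EtOAc/MeOH, rt, monitored
Reagents that add atoms: none
Why: Catalytic hydrogenolysis cleaves the four O-benzyl ethers and the 5-O-(4-benzyloxybenzyl) ether (as p-cresol), while the cyclic benzylic C–O bonds of the chroman and dihydrofuran rings and the quaternary spiro C–O bond are expected to survive mild conditions as they do in debenzylations of flavan-3-ols and 2-aryldihydrobenzofurans; no stereocentre is affected.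

Compound list
1 | phloroglucinol (benzene-1,3,5-triol) | Oc1cc(O)cc(O)c1 | starting material
2 | 4-(benzyloxy)benzyl chloride | ClCc1ccc(OCc2ccccc2)cc1 | starting material
3 | 3,5-bis{[4-(benzyloxy)benzyl]oxy}phenol | Oc1cc(OCc2ccc(OCc3ccccc3)cc2)cc(OCc2ccc(OCc3ccccc3)cc2)c1 | intermediate
4 | allyl bromide | C=CCBr | starting material
5 | 1-(allyloxy)-3,5-bis{[4-(benzyloxy)benzyl]oxy}benzene | C=CCOc1cc(OCc2ccc(OCc3ccccc3)cc2)cc(OCc2ccc(OCc3ccccc3)cc2)c1 | intermediate
6 | 2-allyl-3,5-bis{[4-(benzyloxy)benzyl]oxy}phenol | C=CCc1c(O)cc(OCc2ccc(OCc3ccccc3)cc2)cc1OCc1ccc(OCc2ccccc2)cc1 | intermediate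
7 | 4-(benzyloxy)benzoyl chloride | O=C(Cl)c1ccc(OCc2ccccc2)cc1 | starting material
8 | 2-allyl-3,5-bis{[4-(benzyloxy)benzyl]oxy}phenyl 4-(benzyloxy)benzoate | C=CCc1c(OC(=O)c2ccc(OCc3ccccc3)cc2)cc(OCc2ccc(OCc3ccccc3)cc2)cc1OCc1ccc(OCc2ccccc2)cc1 | intermediate
9 | 2-allyl-1-({1-[4-(benzyloxy)phenyl]vinyl}oxy)-3,5-bis{[4-(benzyloxy)benzyl]oxy}benzene | C=CCc1c(OC(=C)c2ccc(OCc3ccccc3)cc2)cc(OCc2ccc(OCc3ccccc3)cc2)cc1OCc1ccc(OCc2ccccc2)cc1 | intermediate
10 | 5,7-bis{[4-(benzyloxy)benzyl]oxy}-2-[4-(benzyloxy)phenyl]-4H-chromene | C1(c2ccc(OCc3ccccc3)cc2)=CCc2c(OCc3ccc(OCc4ccccc4)cc3)cc(OCc3ccc(OCc4ccccc4)cc3)cc2O1 | intermediate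
11 | trans-[5,7-bis{[4-(benzyloxy)benzyl]oxy}-2-[4-(benzyloxy)phenyl]chroman-3-yl](isopinocampheyl)borane (C2 S; boron on the carbon that becomes C3 S) | O(Cc1ccc(OCc2ccccc2)cc1)c1cc(OCc2ccc(OCc3ccccc3)cc2)c2c(c1)O[C@H](c1ccc(OCc3ccccc3)cc1)[C@@H]([BH][C@@H]5C[C@@H]6C[C@H]([C@H]5C)C6(C)C)C2 | intermediate
12 | (2R,3S)-5,7-bis{[4-(benzyloxy)benzyl]oxy}-2-[4-(benzyloxy)phenyl]chroman-3-ol | O(Cc1ccc(OCc2ccccc2)cc1)c1cc(OCc2ccc(OCc3ccccc3)cc2)c2c(c1)O[C@H](c1ccc(OCc3ccccc3)cc1)[C@@H](O)C2 | intermediate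
13 | (2R,3S)-3-(benzyloxy)-5,7-bis{[4-(benzyloxy)benzyl]oxy}-2-[4-(benzyloxy)phenyl]chromane | O(Cc1ccc(OCc2ccccc2)cc1)c1cc(OCc2ccc(OCc3ccccc3)cc2)c2c(c1)O[C@H](c1ccc(OCc3ccccc3)cc1)[C@@H](OCc1ccccc1)C2 | intermediate
14 | (2R,3S)-3-(benzyloxy)-8-bromo-5,7-bis{[4-(benzyloxy)benzyl]oxy}-2-[4-(benzyloxy)phenyl]chromane | O(Cc1ccc(OCc2ccccc2)cc1)c1cc(OCc2ccc(OCc3ccccc3)cc2)c2c(c1Br)O[C@H](c1ccc(OCc3ccccc3)cc1)[C@@H](OCc1ccccc1)C2 | intermediate
15 | 2',4',6'-trihydroxyacetophenone | CC(=O)c1c(O)cc(O)cc1O | starting material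
16 | 1-[2,4,6-tris(triisopropylsilyloxy)phenyl]ethan-1-one | CC(=O)c1c(O[Si](C(C)C)(C(C)C)C(C)C)cc(O[Si](C(C)C)(C(C)C)C(C)C)cc1O[Si](C(C)C)(C(C)C)C(C)C | intermediate
17 | 2-{(2R,3S)-3-(benzyloxy)-5,7-bis{[4-(benzyloxy)benzyl]oxy}-2-[4-(benzyloxy)phenyl]chroman-8-yl}-1-[2,4,6-tris(triisopropylsilyloxy)phenyl]ethan-1-one | O(Cc1ccc(OCc2ccccc2)cc1)c1cc(OCc2ccc(OCc3ccccc3)cc2)c2c(c1CC(=O)c1c(O[Si](C(C)C)(C(C)C)C(C)C)cc(O[Si](C(C)C)(C(C)C)C(C)C)cc1O[Si](C(C)C)(C(C)C)C(C)C)O[C@H](c1ccc(OCc3ccccc3)cc1)[C@@H](OCc1ccccc1)C2 | intermediate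
18 | 2-{(2R,3S)-3-(benzyloxy)-5,7-bis{[4-(benzyloxy)benzyl]oxy}-2-[4-(benzyloxy)phenyl]chroman-8-yl}-2-diazo-1-[2,4,6-tris(triisopropylsilyloxy)phenyl]ethan-1-one | O(Cc1ccc(OCc2ccccc2)cc1)c1cc(OCc2ccc(OCc3ccccc3)cc2)c2c(c1C(=[N+]=[N-])C(=O)c1c(O[Si](C(C)C)(C(C)C)C(C)C)cc(O[Si](C(C)C)(C(C)C)C(C)C)cc1O[Si](C(C)C)(C(C)C)C(C)C)O[C@H](c1ccc(OCc3ccccc3)cc1)[C@@H](OCc1ccccc1)C2 | intermediate
19 | {(2R,3S,8R,9S)-3-(benzyloxy)-5-{[4-(benzyloxy)benzyl]oxy}-2,8-bis[4-(benzyloxy)phenyl]-3,4,8,9-tetrahydro-2H-furo[2,3-h]chromen-9-yl}[2,4,6-tris(triisopropylsilyloxy)phenyl]methanone (8-aryl/9-aroyl cis) | O=C(c1c(O[Si](C(C)C)(C(C)C)C(C)C)cc(O[Si](C(C)C)(C(C)C)C(C)C)cc1O[Si](C(C)C)(C(C)C)C(C)C)[C@H]1c2c(cc(OCc4ccc(OCc5ccccc5)cc4)c3c2O[C@H](c2ccc(OCc4ccccc4)cc2)[C@@H](OCc2ccccc2)C3)O[C@H]1c1ccc(OCc2ccccc2)cc1 | intermediate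
20 | 9-bromo derivative of 19 (bromine trans to the 8-aryl group, other centres unchanged) | O=C(c1c(O[Si](C(C)C)(C(C)C)C(C)C)cc(O[Si](C(C)C)(C(C)C)C(C)C)cc1O[Si](C(C)C)(C(C)C)C(C)C)[C@@]1(Br)c2c(cc(OCc4ccc(OCc5ccccc5)cc4)c3c2O[C@H](c2ccc(OCc4ccccc4)cc2)[C@@H](OCc2ccccc2)C3)O[C@H]1c1ccc(OCc2ccccc2)cc1 | intermediate
21 | (2S,2'R,3'S,8'S)-3'-(benzyloxy)-5'-{[4-(benzyloxy)benzyl]oxy}-2',8'-bis[4-(benzyloxy)phenyl]-4,6-dihydroxy-3',4'-dihydro-2'H,3H,8'H-spiro[1-benzofuran-2,9'-furo[2,3-h]chromen]-3-one | O=C1c2c(O)cc(O)cc2O[C@]12c1c(cc(OCc4ccc(OCc5ccccc5)cc4)c3c1O[C@H](c1ccc(OCc4ccccc4)cc1)[C@@H](OCc1ccccc1)C3)O[C@H]2c1ccc(OCc2ccccc2)cc1 | intermediate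
22 | CNP0228515.1, (2S,2'R,3'S,8'S)-3',4,5',6-tetrahydroxy-2',8'-bis(4-hydroxyphenyl)-3',4'-dihydro-2'H,3H,8'H-spiro[1-benzofuran-2,9'-furo[2,3-h]chromen]-3-one | O=C1c2c(O)cc(O)cc2O[C@]12c1c(cc(O)c3c1O[C@H](c1ccc(O)cc1)[C@@H](O)C3)O[C@H]2c1ccc(O)cc1 | target

Total step count: 14. Longest linear sequence: 13 steps (steps 1–8 and 10–14; step 9 is a one-step branch).

Steps most likely to fail

Step 12. Attack of an ortho silyloxy oxygen of the aroyl group on the rhodium carbenoid (oxonium-ylide formation with silyl transfer) or Wolff rearrangement may outrun the 1,5-C–H insertion, and the crowded, di-ortho-substituted carbenoid may erode facial discrimination. The fallback sets out from 14 and uses an ester as the acceptor, so that no oxygen sits within reach of the carbenoid. Palladium-catalysed coupling of 14 with the Reformatsky reagent of ethyl bromoacetate should give the ethyl arylacetate F1. Diazo transfer (p-ABSA, DBU) should give the aryl diazoacetate F2. Rh2(S-PTTL)4-catalysed C–H insertion, the directly precedented aryl diazoacetate case, should give the cis-dihydrofuran ester F3. Addition of 2,4,6-tris(triisopropylsilyloxy)phenylcerium dichloride (weakly basic; single addition to the hindered ester) at −78 °C should then give ketone 19, where the route is rejoined.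

Step 13. Loss of HBr from the tertiary bromide (aromatization to the benzofuran), ionization with poor facial selectivity in the C–O closure, or halogenation of an electron-rich ring may compete with the displacement. The fallback sets out from 19 and replaces halide displacement by a cationic cyclodehydration under product-stability control. Enolate hydroxylation (KHMDS, then Davis oxaziridine) should give the tertiary α-hydroxy ketone F4. TBAF should remove the three silyl groups to give the tetrol F5. Mild acid (PPTS, toluene) should then ionize the tertiary alcohol, which is stabilized by the ortho/para-oxygenated aryl group, and the ortho-phenol closes the benzofuranone to the less congested isomer, rejoining the route at 21.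

Step 5. The titanium methylidene may stall at the acyclic enol ether, or consume the allyl group by isomerization or oligomerization before ring closure. The fallback sets out from 8 and forms the same C2=C3 bond by reductive carbonyl coupling instead of metathesis. Oxidative cleavage of the allyl terminus (OsO4 cat., NaIO4, 2,6-lutidine) should give the arylacetaldehyde ester F6. Intramolecular low-valent-titanium aldehyde–ester coupling (McMurry type; TiCl3, Zn, DME, reflux) should then close the pyran ring and return to the route at 10.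

Further compounds
F1 | step 12 | ethyl 2-{(2R,3S)-3-(benzyloxy)-5,7-bis{[4-(benzyloxy)benzyl]oxy}-2-[4-(benzyloxy)phenyl]chroman-8-yl}acetate | O(Cc1ccc(OCc2ccccc2)cc1)c1cc(OCc2ccc(OCc3ccccc3)cc2)c2c(c1CC(=O)OCC)O[C@H](c1ccc(OCc3ccccc3)cc1)[C@@H](OCc1ccccc1)C2
F2 | step 12 | ethyl 2-{(2R,3S)-3-(benzyloxy)-5,7-bis{[4-(benzyloxy)benzyl]oxy}-2-[4-(benzyloxy)phenyl]chroman-8-yl}-2-diazoacetate | O(Cc1ccc(OCc2ccccc2)cc1)c1cc(OCc2ccc(OCc3ccccc3)cc2)c2c(c1C(=[N+]=[N-])C(=O)OCC)O[C@H](c1ccc(OCc3ccccc3)cc1)[C@@H](OCc1ccccc1)C2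
F3 | step 12 | ethyl (2R,3S,8R,9S)-3-(benzyloxy)-5-{[4-(benzyloxy)benzyl]oxy}-2,8-bis[4-(benzyloxy)phenyl]-3,4,8,9-tetrahydro-2H-furo[2,3-h]chromene-9-carboxylate (8,9-cis) | CCOC(=O)[C@H]1c2c(cc(OCc4ccc(OCc5ccccc5)cc4)c3c2O[C@H](c2ccc(OCc4ccccc4)cc2)[C@@H](OCc2ccccc2)C3)O[C@H]1c1ccc(OCc2ccccc2)cc1
F4 | step 13 | 9-hydroxy derivative of 19 (hydroxyl trans to the 8-aryl group, other centres unchanged) | O=C(c1c(O[Si](C(C)C)(C(C)C)C(C)C)cc(O[Si](C(C)C)(C(C)C)C(C)C)cc1O[Si](C(C)C)(C(C)C)C(C)C)[C@@]1(O)c2c(cc(OCc4ccc(OCc5ccccc5)cc4)c3c2O[C@H](c2ccc(OCc4ccccc4)cc2)[C@@H](OCc2ccccc2)C3)O[C@H]1c1ccc(OCc2ccccc2)cc1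
F5 | step 13 | tris-desilylated F4, the 9-hydroxy-9-(2,4,6-trihydroxybenzoyl) compound | O=C(c1c(O)cc(O)cc1O)[C@@]1(O)c2c(cc(OCc4ccc(OCc5ccccc5)cc4)c3c2O[C@H](c2ccc(OCc4ccccc4)cc2)[C@@H](OCc2ccccc2)C3)O[C@H]1c1ccc(OCc2ccccc2)cc1
F6 | step 5 | 3,5-bis{[4-(benzyloxy)benzyl]oxy}-2-(2-oxoethyl)phenyl 4-(benzyloxy)benzoate | O=CCc1c(OC(=O)c2ccc(OCc3ccccc3)cc2)cc(OCc2ccc(OCc3ccccc3)cc2)cc1OCc1ccc(OCc2ccccc2)cc1
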